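**Retrosynthetic overview**
1. Ring D (dimethylpyran, O–CMe2 bond): oxa-6π opening to an ortho-quinone methide. This leads back to the free 4'-phenol flanked by two prenyl groups, (2S)-sophoranone.
2. Ring C (O1–C2 bond): retro-oxa-Michael to the acyclic triprenylated chalcone sophoradin. Both closures are run in one flask on the unprotected triol, and C2 is set in the first of them.
3. Chalcone Cα=Cβ: Claisen–Schmidt union of 3-prenylresacetophenone with 4-hydroxy-3,5-diprenylbenzaldehyde, without protecting groups.
4. Three aryl–prenyl bonds: direct ortho C-prenylation of 2,4-dihydroxyacetophenone and 4-hydroxybenzaldehyde with prenyl bromide.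
5. Ring order: rings A (resorcinol-derived) and B (2-aryl) are bought as arenes, ring C is closed first, ring D last.

Assumption: 3-{[3,5-bis(trifluoromethyl)phenyl]amino}-4-{[(9R)-6'-methoxycinchonan-9-yl]amino}cyclobut-3-ene-1,2-dione (quinidine-derived) is taken to give the 2S sense, by analogy with its Si-face delivery of nucleophiles to chalcones; the sense is checked by circular dichroism on the first run, and if it is opposite the (8α,9S) quinine-derived pseudo-enantiomer is used with nothing else changed.

**Step 1**
Reactants: 1 2,4-dihydroxyacetophenone; 2 prenyl bromide (1-bromo-3-methylbut-2-ene)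
Product: 3 1-[2,4-dihydroxy-3-(3-methylbut-2-en-1-yl)phenyl]ethan-1-one
Conditions: KOH (1.1 equiv), H2O, 0 °C to rt, 16 h; chromatography
Reagents that add atoms: prenyl bromide (2), CC(C)=CCBr
Why: Ortho C-alkylation of an ambident phenoxide (nuclear prenylation, SN2 at the primary allylic carbon), in which water hydrogen-bonds and shields the oxygen so that carbon attacks, and C3, ortho to both oxygens, is the most nucleophilic ring position; the 5-prenyl isomer and the 4-O-prenyl ether are separated and no stereocentre is formed.

**Step 2**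
Reactants: 4 4-hydroxybenzaldehyde; 2 prenyl bromide (2.3 equiv)
Product: 6 4-hydroxy-3,5-bis(3-methylbut-2-en-1-yl)benzaldehyde, via 4-hydroxy-3-prenylbenzaldehyde 5 (not isolated)
Conditions: KOH (2.3 equiv), H2O, 0 °C to rt, 24 h; chromatography
Reagents that add atoms: prenyl bromide (2), CC(C)=CCBr
Why: Two successive ortho C-alkylations of the ambident phenoxide (nuclear prenylation), in which the para position is blocked by the formyl group and mono-prenylated 5 is deprotonated again and alkylated at the remaining ortho carbon; O-prenyl ethers are separated, left-over 5 is recycled, and no stereocentre is formed.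

**Step 3**
Reactants: 3 1-[2,4-dihydroxy-3-(3-methylbut-2-en-1-yl)phenyl]ethan-1-one; 6 4-hydroxy-3,5-bis(3-methylbut-2-en-1-yl)benzaldehyde
Product: 8 sophoradin = (E)-2',4',4-trihydroxy-3,5,3'-triprenylchalcone, via racemic aldol adduct 7 (not isolated)
Conditions: KOH (60% aq, 20 equiv), EtOH, Ar, rt to 45 °C, 48 h; then 1 M HCl, 0 °C, pH 4; recrystallise
Reagents that add atoms: none
Why: Claisen–Schmidt condensation (crossed aldol, then E1cB loss of hydroxide assisted by the para-phenoxide), in which only 3 can enolise and only 6 carries an aldehyde, the prenyl groups are inert to hydroxide, the excess base holds the product as the ring-open polyanion so that no racemic flavanone forms, the conjugated E-alkene is the thermodynamic outcome, and the stereocentre of 7 is lost again.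

**Step 4**
Reactants: 8 sophoradin
Product: 11 (2S)-sophoranochromene (target), via (2S)-sophoranone 9 (not isolated), via ortho-quinone methide 10 (not isolated)
Conditions: first 3-{[3,5-bis(trifluoromethyl)phenyl]amino}-4-{[(9R)-6'-methoxycinchonan-9-yl]amino}cyclobut-3-ene-1,2-dione (15 mol%), PhMe/CH2Cl2 4:1 (0.05 M), 25 °C, 48 h (to about 85% conversion); then CF3CO2H (15 mol%), DDQ (2,3-dichloro-5,6-dicyano-1,4-benzoquinone, 1.05 equiv), 0 °C to 25 °C, 2 h; chromatography, recrystallise
Reagents that add atoms: none
Why: Proposed new method: a one-flask copy of the chalcone isomerase and prenylphenol cyclase sequence, in which the two squaramide N–H bonds bind the enone carbonyl in place of its internal hydrogen bond while the quinuclidine nitrogen takes the proton of the 2'-OH, so that the oxygen closes ring C by 6-endo-trig intramolecular oxa-Michael addition to the Si face of the β-carbon and sets C2 as S (closest known reaction type: cinchona thiourea or squaramide catalysed asymmetric cyclisation of 2'-hydroxychalcones to flavanones), after which CF3CO2H protonates the amine and freezes the reversible addition, and DDQ removes hydride from the benzylic-allylic CH2 of either of the two equivalent prenyl groups of ring B, now an electron-rich 2,4,6-trialkylphenol that reacts at 0 °C whereas the acyl-deactivated ring A prenylphenol and the C2–H bond are known to need refluxing solvent, to give ortho-quinone methide 10, whose oxa-6π electrocyclisation closes ring D (closest known reaction type: DDQ cyclodehydrogenation of ortho-prenylphenols to 2,2-dimethyl-2H-chromenes), leaves C2 untouched and caps the 4'-OH that would otherwise assist racemisation.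

**Compound list**
1 | 2,4-dihydroxyacetophenone | CC(=O)c1ccc(O)cc1O | starting material
2 | prenyl bromide (1-bromo-3-methylbut-2-ene) | CC(C)=CCBr | starting material
3 | 1-[2,4-dihydroxy-3-(3-methylbut-2-en-1-yl)phenyl]ethan-1-one | CC(=O)c1ccc(O)c(CC=C(C)C)c1O | intermediate
4 | 4-hydroxybenzaldehyde | O=Cc1ccc(O)cc1 | starting material
5 | 4-hydroxy-3-(3-methylbut-2-en-1-yl)benzaldehyde (not isolated) | CC(C)=CCc1cc(C=O)ccc1O | intermediate
6 | 4-hydroxy-3,5-bis(3-methylbut-2-en-1-yl)benzaldehyde | CC(C)=CCc1cc(C=O)cc(CC=C(C)C)c1O | intermediate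
7 | racemic aldol adduct, 1-[2,4-dihydroxy-3-prenylphenyl]-3-hydroxy-3-[4-hydroxy-3,5-diprenylphenyl]propan-1-one (not isolated) | CC(C)=CCc1cc(C(O)CC(=O)c2ccc(O)c(CC=C(C)C)c2O)cc(CC=C(C)C)c1O | intermediate
8 | sophoradin, (2E)-1-[2,4-dihydroxy-3-(3-methylbut-2-en-1-yl)phenyl]-3-[4-hydroxy-3,5-bis(3-methylbut-2-en-1-yl)phenyl]prop-2-en-1-one | CC(C)=CCc1cc(/C=C/C(=O)c2ccc(O)c(CC=C(C)C)c2O)cc(CC=C(C)C)c1O | intermediate
9 | (2S)-sophoranone, (2S)-7-hydroxy-2-[4-hydroxy-3,5-bis(3-methylbut-2-en-1-yl)phenyl]-8-(3-methylbut-2-en-1-yl)-2,3-dihydro-4H-chromen-4-one (not isolated) | CC(C)=CCc1cc([C@@H]2CC(=O)c3ccc(O)c(CC=C(C)C)c3O2)cc(CC=C(C)C)c1O | intermediate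
10 | ortho-quinone methide of 9: ring B is a cyclohexa-2,4-dienone carrying a Z-configured exocyclic 3-methylbut-2-enylidene group next to the carbonyl, C2 still S (not isolated) | O=C1C(CC=C(C)C)=CC([C@@H]2CC(=O)c3ccc(O)c(CC=C(C)C)c3O2)=C/C1=C/C=C(C)C | intermediate
11 | (2S)-sophoranochromene, (2S)-2-[2,2-dimethyl-8-(3-methylbut-2-en-1-yl)-2H-chromen-6-yl]-7-hydroxy-8-(3-methylbut-2-en-1-yl)-2,3-dihydro-4H-chromen-4-one (CNP0110366.1) | CC(C)=CCc1cc([C@@H]2CC(=O)c3ccc(O)c(CC=C(C)C)c3O2)cc2c1OC(C)(C)C=C2 | target

**Totals**
Total step count: 4.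
Longest linear sequence: 3 (step 1 or step 2, then steps 3 and 4).

**Three steps most likely to fail**

**Step 4.**
- The chalcone is unactivated and the addition is reversible, so the ee falls as equilibrium is approached.
- The acidic 4'-OH of ring A competes with the 2'-OH for the amine. In these aprotic solvents that should only slow the reaction.
- DDQ could also attack the ring A prenyl group or C2–H.

The fallback takes the stereochemistry from a kinetic resolution instead of an asymmetric ring closure. It sets out from 8. NaOAc in refluxing EtOH closes ring C to racemic sophoranone F1. DDQ in toluene at 0 °C to rt then gives racemic sophoranochromene F2. Noyori–Ikariya asymmetric transfer hydrogenation follows, with RuCl[(R,R)-TsDPEN](p-cymene) (1 mol%) in HCO2H/Et3N 5:2 and EtOAc, stopped near 55% conversion. It reduces the matched 2R ketone to the cis alcohol (2R,4R)-flavan-4-ol F3 and leaves the 2S ketone, which is separated by chromatography. The fallback comes back to the route at 11, with at most 50% from F2. If the oxidation fails rather than the ee, the fallback given for step 3 bypasses it as well.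

**Step 3.** Under the conditions aldehyde 6 is a phenoxide, hence a vinylogous carboxylate and a poor electrophile, and the enolate of 3 is a trianion.

The fallback closes ring D before the coupling, so that the aldehyde has no acidic proton and the ring order is reversed. It sets out from 6, with partner 3 unchanged.
- DDQ in refluxing toluene gives 2,2-dimethyl-8-(3-methylbut-2-en-1-yl)-2H-chromene-6-carbaldehyde F4.
- Claisen–Schmidt condensation of this aldehyde with 3 (KOH, EtOH, rt, then HCl) gives sophoradochromene F5.
- 3-{[3,5-bis(trifluoromethyl)phenyl]amino}-4-{[(9R)-6'-methoxycinchonan-9-yl]amino}cyclobut-3-ene-1,2-dione (15 mol%) in toluene closes ring C last on a substrate without a free ring B phenol.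

It comes back to the route at 11, at the cost of one more step.

**Step 2.** O-alkylation, hydrolysis of the bromide and stalling at 5 all compete with double C-alkylation, so 15–30% is expected.

The fallback replaces phenoxide alkylation by cross-coupling. It sets out from 4. Br2 (2.1 equiv) in AcOH gives 3,5-dibromo-4-hydroxybenzaldehyde F6. A double Stille coupling with tributyl(3-methylbut-2-en-1-yl)stannane (2.4 equiv), Pd(PPh3)4 (5 mol%), DMF, 100 °C then joins both prenyl groups through their tin-bearing carbon. It comes back to the route at 6.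

**Further compounds**
F1 | step 4 | racemic sophoranone | CC(C)=CCc1cc(C2CC(=O)c3ccc(O)c(CC=C(C)C)c3O2)cc(CC=C(C)C)c1O
F2 | step 4 | racemic sophoranochromene | CC(C)=CCc1cc(C2CC(=O)c3ccc(O)c(CC=C(C)C)c3O2)cc2c1OC(C)(C)C=C2
F3 | step 4 | (2R,4R)-2-[2,2-dimethyl-8-(3-methylbut-2-en-1-yl)-2H-chromen-6-yl]-8-(3-methylbut-2-en-1-yl)-3,4-dihydro-2H-chromene-4,7-diol (cis flavan-4-ol) | CC(C)=CCc1cc([C@H]2C[C@@H](O)c3ccc(O)c(CC=C(C)C)c3O2)cc2c1OC(C)(C)C=C2
F4 | step 3 | 2,2-dimethyl-8-(3-methylbut-2-en-1-yl)-2H-chromene-6-carbaldehyde | CC(C)=CCc1cc(C=O)cc2c1OC(C)(C)C=C2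
F5 | step 3 | sophoradochromene, (2E)-1-[2,4-dihydroxy-3-(3-methylbut-2-en-1-yl)phenyl]-3-[2,2-dimethyl-8-(3-methylbut-2-en-1-yl)-2H-chromen-6-yl]prop-2-en-1-one | CC(C)=CCc1cc(/C=C/C(=O)c3ccc(O)c(CC=C(C)C)c3O)cc2c1OC(C)(C)C=C2
F6 | step 2 | 3,5-dibromo-4-hydroxybenzaldehyde | O=Cc1cc(Br)c(O)c(Br)c1
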